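**Plan**

- Cuts: (i) C4(top unit)–C8(middle unit), made by base-induced para-quinone methide formation and phenolate C-alkylation; (ii) C4(middle)–C8(bottom), made by aryllithium addition to a flavan-4-one and ionic reduction; (iii) in the common 5-deoxy monomer, O1–C8a and C3–C4 of ring C, made together.
- Enabling feature: C4 sits on C4a, ortho to C8a of ring A, and C3 lies between the oxygen-bearing C2 and C4. A nitrile carbon as C4 therefore accepts a dithiane (acyl-anion) carbon as C3 and at the same time activates the C8a–F bond toward the C2 alkoxide.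
- Forward: carbinol 5 (C2, C3, ring B) and ring A fluoronitrile 8 give ring C in one flask (step 5). Redox adjustment gives the all-cis diol 15, which serves both as top-unit precursor and as middle-unit ketone.
- Assembly: ketone 20 plus 8-lithio-epicatechin gives the 4α link; quinone methide from 18 plus the phenolate of 27 gives the 4β link; hydrogenolysis finishes.
- Stereochemistry: C2 from CBS reduction; C3 from LiBH(s-Bu)3 (cis); middle C4 from hydride anti to 3-OTBS; top C4 from attack anti to C3–O; bottom unit from (−)-epicatechin.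
- Helpers removed later: dithiane (C3), ketimine/ketone (C4), Br at C6 (and C8 of the top unit), silyl and benzyl ethers.

Key step: step 5

Remark: flavan numbering is used (O1, C2–C4, C4a, C5–C8, C8a) and α is the face of the C2 aryl group; the C4 carbinol configurations drawn for 13–15 and 25 are the expected ones and are erased in steps 12, 17 and 19.

**Step 1**
Reactants: 1 methyl 3,4,5-tris(benzyloxy)benzoate; 2 1,3-dithiane
Product: 4 (1,3-dithian-2-yl)[3,4,5-tris(benzyloxy)phenyl]methanone, via 2-lithio-1,3-dithiane 3 (not isolated)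
Conditions: 2 (2.2 equiv), n-BuLi (2.1 equiv), THF, −30 °C; then 1, −78 → 0 °C; H2O
Reagents that add atoms: none
Why: Corey–Seebach acylation of a lithiated dithiane by an ester, in which the second equivalent of 3 deprotonates the acidic product and so stops over-addition.

**Step 2**
Reactants: 4 (1,3-dithian-2-yl)[3,4,5-tris(benzyloxy)phenyl]methanone
Product: 5 (R)-(1,3-dithian-2-yl)[3,4,5-tris(benzyloxy)phenyl]methanol
Conditions: 2-methyl-CBS-oxazaborolidine (0.2 equiv) of the required handedness, BH3·SMe2, THF, −20 °C; aqueous work-up; recrystallization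
Reagents that add atoms: none
Why: Corey–Bakshi–Shibata reduction, in which the aryl group is expected to act as the large substituent and the catalyst enantiomer is chosen so that hydride is delivered to the face that gives the R carbinol (future C2), with the enantiomeric purity to be raised by recrystallization.

**Step 3**
Reactants: 6 2-fluoro-4-hydroxybenzonitrile
Product: 7 5-bromo-2-fluoro-4-hydroxybenzonitrile
Conditions: NBS (1.05 equiv), MeCN, 0 → 23 °C
Reagents that add atoms: N-bromosuccinimide, O=C1CCC(=O)N1Br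
Why: Electrophilic aromatic bromination ortho to the phenol, expected at C5 (para to fluorine) as the less hindered of the two ortho positions.

**Step 4**
Reactants: 7 5-bromo-2-fluoro-4-hydroxybenzonitrile
Product: 8 5-bromo-2-fluoro-4-[(triisopropylsilyl)oxy]benzonitrile
Conditions: TIPSCl, imidazole, DMF, 23 °C
Reagents that add atoms: triisopropylsilyl chloride, CC(C)[Si](Cl)(C(C)C)C(C)C
Why: Standard phenol silylation, giving a phenol mask that tolerates organolithium reagents and is later removed by fluoride.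

**Step 5**
Reactants: 5 (R)-(1,3-dithian-2-yl)[3,4,5-tris(benzyloxy)phenyl]methanol; 8 5-bromo-2-fluoro-4-[(triisopropylsilyl)oxy]benzonitrile
Product: 12 (2R)-6-bromo-2-[3,4,5-tris(benzyloxy)phenyl]-7-[(triisopropylsilyl)oxy]spiro[chromane-3,2'-[1,3]dithian]-4-one, via dilithio dianion 9 (not isolated), via open-chain N-lithio ketimine 10 (not isolated), via cyclic N-lithio ketimine 11 (not isolated)
Conditions: 5, n-BuLi (2.05 equiv), TMEDA, THF, −78 → −20 °C; then 8, −78 → 23 °C (→ 50 °C); then aq. HCl (1 M), THF, 23 °C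
Reagents that add atoms: water, O
Why: Proposed new method: the β-oxido 2-lithio-1,3-dithiane 9 (the alkoxide blocks β-elimination) adds through C3 to the nitrile carbon C4, the C2 lithium alkoxide of 10 then displaces fluoride at C8a by addition–elimination with the ortho C=N group and the para bromine stabilising the Meisenheimer intermediate, and aqueous acid hydrolyses ketimine 11 to the ketone. The closest known reactions are the addition of lithiated dithianes to nitriles and the tandem carbanion addition/SNAr ring closures of ortho-fluorobenzonitriles and ortho-fluoroaryl ketones used for chromanones and chromones. Ring C closes in the 6-exo-trig mode at C8a (SNAr) after the intermolecular C3–C4 bond formation. No new stereocenter arises (C3 is a symmetric spiro dithioketal carbon, C4 is sp2), and C2 is carried over from 5 because the metallated ketimine offers neither an enolisable position nor a retro-aldol exit. The step needs C-attack at the nitrile before O-attack at C–F (secured by the far higher nucleophilicity of the carbanion at −78 °C) and displacement of fluoride and not bromide (secured by the position ortho to C=N and the leaving-group order of SNAr).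

**Step 6**
Reactants: 12 (2R)-6-bromo-2-[3,4,5-tris(benzyloxy)phenyl]-7-[(triisopropylsilyl)oxy]spiro[chromane-3,2'-[1,3]dithian]-4-one
Product: 13 (2R,4R)-6-bromo-2-[3,4,5-tris(benzyloxy)phenyl]-7-[(triisopropylsilyl)oxy]spiro[chromane-3,2'-[1,3]dithian]-4-ol
Conditions: NaBH4, THF/MeOH, 0 °C
Reagents that add atoms: none
Why: Borohydride reduction of the aryl ketone, which masks C4 so that C3 can be unveiled without forming a 3,4-dione; axial hydride delivery should place the 4-OH cis to the C2 aryl group.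

**Step 7**
Reactants: 13 (2R,4R)-6-bromo-2-[3,4,5-tris(benzyloxy)phenyl]-7-[(triisopropylsilyl)oxy]spiro[chromane-3,2'-[1,3]dithian]-4-ol
Product: 14 (2R,4R)-6-bromo-4-hydroxy-2-[3,4,5-tris(benzyloxy)phenyl]-7-[(triisopropylsilyl)oxy]chroman-3-one
Conditions: I2, NaHCO3, acetone/H2O, 0 °C; used at once
Reagents that add atoms: water, O
Why: Buffered oxidative hydrolysis of the dithioketal releases the C3 ketone under near-neutral conditions that should not isomerize the α-ketol.

**Step 8**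
Reactants: 14 (2R,4R)-6-bromo-4-hydroxy-2-[3,4,5-tris(benzyloxy)phenyl]-7-[(triisopropylsilyl)oxy]chroman-3-one
Product: 15 (2R,3R,4R)-6-bromo-2-[3,4,5-tris(benzyloxy)phenyl]-7-[(triisopropylsilyl)oxy]chromane-3,4-diol
Conditions: LiBH(s-Bu)3 (2.5 equiv), THF, −78 °C
Reagents that add atoms: none
Why: Bulky-hydride reduction of a 2-aryl-chroman-3-one, where equatorial attack anti to the C2 aryl group gives the axial 3-OH cis to it, the same tactic that turns catechin-type 3-ketones into epi-series alcohols.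

**Step 9**
Reactants: 15 (2R,3R,4R)-6-bromo-2-[3,4,5-tris(benzyloxy)phenyl]-7-[(triisopropylsilyl)oxy]chromane-3,4-diol
Product: 16 cis-fused 3,4-cyclic carbonate of 15
Conditions: 1,1'-carbonyldiimidazole (1.5 equiv), DMAP (cat.), CH2Cl2, 23 °C
Reagents that add atoms: 1,1'-carbonyldiimidazole, O=C(n1ccnc1)n1ccnc1
Why: Cyclic carbonate formation from a cis-1,2-diol, which turns the C4 oxygen into a leaving group whose departure leaves no protecting group on O3.

**Step 10**
Reactants: 16 cis-fused 3,4-cyclic carbonate of 15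
Product: 17 cis-fused 3,4-cyclic carbonate of (2R,3R,4R)-6-bromo-2-[3,4,5-tris(benzyloxy)phenyl]chromane-3,4,7-triol
Conditions: n-Bu4NF (1.1 equiv), AcOH (1.5 equiv), THF, 0 °C
Reagents that add atoms: none
Why: Fluoride cleavage of the aryl silyl ether, buffered so that the phenol stays protonated and the para-benzylic carbonate is not expelled early.

**Step 11**
Reactants: 17 cis-fused 3,4-cyclic carbonate of (2R,3R,4R)-6-bromo-2-[3,4,5-tris(benzyloxy)phenyl]chromane-3,4,7-triol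
Product: 18 cis-fused 3,4-cyclic carbonate of (2R,3R,4R)-6,8-dibromo-2-[3,4,5-tris(benzyloxy)phenyl]chromane-3,4,7-triol
Conditions: NBS (1.05 equiv), CH2Cl2/MeCN, −40 → 0 °C
Reagents that add atoms: N-bromosuccinimide, O=C1CCC(=O)N1Br
Why: Phenol-directed electrophilic bromination at C8, the only free ortho position, which caps ring A of the top unit against self-condensation.

**Step 12**
Reactants: 15 (2R,3R,4R)-6-bromo-2-[3,4,5-tris(benzyloxy)phenyl]-7-[(triisopropylsilyl)oxy]chromane-3,4-diol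
Product: 19 (2R,3S)-6-bromo-3-hydroxy-2-[3,4,5-tris(benzyloxy)phenyl]-7-[(triisopropylsilyl)oxy]chroman-4-one
Conditions: MnO2 (excess), CH2Cl2, 23 °C
Reagents that add atoms: none
Why: Selective MnO2 oxidation of the benzylic C4 carbinol, which leaves the non-benzylic cis 3-OH untouched under neutral conditions.

**Step 13**
Reactants: 19 (2R,3S)-6-bromo-3-hydroxy-2-[3,4,5-tris(benzyloxy)phenyl]-7-[(triisopropylsilyl)oxy]chroman-4-one
Product: 20 (2R,3S)-6-bromo-3-[(tert-butyldimethylsilyl)oxy]-2-[3,4,5-tris(benzyloxy)phenyl]-7-[(triisopropylsilyl)oxy]chroman-4-one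
Conditions: TBSOTf, 2,6-lutidine, CH2Cl2, −78 °C
Reagents that add atoms: tert-butyldimethylsilyl triflate, CC(C)(C)[Si](C)(C)OS(=O)(=O)C(F)(F)F
Why: Silylation under weakly basic low-temperature conditions, which should not epimerize the 2,3-cis α-silyloxy ketone.

**Step 14**
Reactants: 21 (−)-epicatechin
Product: 22 (2R,3R)-3,5,7-tris(benzyloxy)-2-[3,4-bis(benzyloxy)phenyl]chromane
Conditions: NaH, BnBr (5.5 equiv), DMF, −10 → 23 °C
Reagents that add atoms: benzyl bromide, BrCc1ccccc1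
Why: Williamson perbenzylation, with fast O-alkylation at low temperature to outrun base-induced C2 epimerization.

**Step 15**
Reactants: 22 (2R,3R)-3,5,7-tris(benzyloxy)-2-[3,4-bis(benzyloxy)phenyl]chromane
Product: 23 (2R,3R)-8-bromo-3,5,7-tris(benzyloxy)-2-[3,4-bis(benzyloxy)phenyl]chromane
Conditions: NBS (1.0 equiv), CH2Cl2, −40 → 0 °C
Reagents that add atoms: N-bromosuccinimide, O=C1CCC(=O)N1Br
Why: Electrophilic bromination of a 5,7-dialkoxyflavan, which is regioselective for C8 as established for benzylated catechins.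

**Step 16**
Reactants: 23 (2R,3R)-8-bromo-3,5,7-tris(benzyloxy)-2-[3,4-bis(benzyloxy)phenyl]chromane; 20 (2R,3S)-6-bromo-3-[(tert-butyldimethylsilyl)oxy]-2-[3,4,5-tris(benzyloxy)phenyl]-7-[(triisopropylsilyl)oxy]chroman-4-one
Product: 25 6-bromo-3-[(tert-butyldimethylsilyl)oxy]-4-[(2R,3R)-3,5,7-tris(benzyloxy)-2-(3,4-bis(benzyloxy)phenyl)chroman-8-yl]-2-[3,4,5-tris(benzyloxy)phenyl]-7-[(triisopropylsilyl)oxy]chroman-4-ol (2α-aryl; 3α-OTBS; 4β-aryl; 4α-OH), via 8-lithio flavan 24 (not isolated)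
Conditions: 23, t-BuLi (2.0 equiv), THF, −78 °C; then 20, −78 °C; H2O
Reagents that add atoms: none
Why: Halogen–lithium exchange followed by 1,2-addition of the C8 aryllithium to the flavan-4-one, expected anti to the 3-OTBS group; the new carbinol center is ionized in the next step.

**Step 17**
Reactants: 25 tertiary 4-aryl carbinol
Product: 26 6-bromo-3-O-(tert-butyldimethylsilyl)-7-O-(triisopropylsilyl)-3',4',5'-tri-O-benzyl-epirobinetinidol-(4α→8)-penta-O-benzylepicatechin (middle unit 2α-aryl; 3α-OTBS; 4α-aryl)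
Conditions: n-Bu3SnH (3 equiv), CF3CO2H, CH2Cl2, 0 °C
Reagents that add atoms: none
Why: Ionic hydrogenation of the doubly benzylic tertiary alcohol, in which the tin hydride attacks the C4 cation from the β face anti to the 3-OTBS group and so leaves the epicatechin unit α (3,4-cis), as known for 4-aryl-flavan-4-ols of the epi series.

**Step 18**
Reactants: 26 silylated 4α→8 dimer
Product: 27 6-bromo-3',4',5'-tri-O-benzyl-epirobinetinidol-(4α→8)-penta-O-benzylepicatechin (free 7-OH and 3-OH on the upper unit)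
Conditions: n-Bu4NF (4 equiv), THF, 23 → 50 °C
Reagents that add atoms: none
Why: Fluoride desilylation removes the aryl TIPS and the hindered secondary TBS ether together and frees the phenol needed as nucleophile.

**Step 19**
Reactants: 18 dibromo phenol cyclic carbonate; 27 dimer phenol
Product: 29 6,8-dibromo-3',4',5'-tri-O-benzyl-epirobinetinidol-(4β→8)-6-bromo-3',4',5'-tri-O-benzyl-epirobinetinidol-(4α→8)-penta-O-benzylepicatechin, via quinone methide 28 (not isolated)
Conditions: 18 (1.2 equiv), 27 (1.0 equiv), Cs2CO3 (2.5 equiv), CH2Cl2/CF3CH2OH (4:1), −20 → 23 °C; aq. citric acid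
Reagents that add atoms: none
Why: Base-induced 1,6-elimination of the carbonate gives the para-quinone methide, which is C-alkylated by the phenolate of 27 at C8, its only free ortho position (conjugate Friedel–Crafts-type addition, the proposed biosynthetic mode), with attack anti to the C3 oxygen setting the 3,4-trans (4β) center; CO2 is lost on work-up.

**Step 20**
Reactants: 29 protected tribromo trimer
Product: 30 epirobinetinidol-(4β→8)-epirobinetinidol-(4α→8)-epicatechin
Conditions: H2 (1 atm), Pd(OH)2/C, NaOAc (3.5 equiv), THF/MeOH/H2O, 23 °C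
Reagents that add atoms: none
Why: Catalytic hydrogenolysis removes the eleven benzyl ethers and the three aryl bromides in one operation without touching the stereocenters.

**Compound list**

1 | methyl 3,4,5-tris(benzyloxy)benzoate | COC(=O)c1cc(OCc2ccccc2)c(OCc2ccccc2)c(OCc2ccccc2)c1 | starting material
2 | 1,3-dithiane | C1CSCSC1 | starting material
3 | 2-lithio-1,3-dithiane | [Li]C1SCCCS1 | intermediate
4 | (1,3-dithian-2-yl)[3,4,5-tris(benzyloxy)phenyl]methanone | O=C(c1cc(OCc2ccccc2)c(OCc2ccccc2)c(OCc2ccccc2)c1)C1SCCCS1 | intermediate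
5 | (R)-(1,3-dithian-2-yl)[3,4,5-tris(benzyloxy)phenyl]methanol | O[C@H](c1cc(OCc2ccccc2)c(OCc2ccccc2)c(OCc2ccccc2)c1)C1SCCCS1 | intermediate
6 | 2-fluoro-4-hydroxybenzonitrile | N#Cc1ccc(O)cc1F | starting material
7 | 5-bromo-2-fluoro-4-hydroxybenzonitrile | N#Cc1cc(Br)c(O)cc1F | intermediate
8 | 5-bromo-2-fluoro-4-[(triisopropylsilyl)oxy]benzonitrile | N#Cc1cc(Br)c(O[Si](C(C)C)(C(C)C)C(C)C)cc1F | intermediate
9 | O,C-dilithio derivative of 5 (lithium alkoxide; lithium at dithiane C2) | [Li]O[C@H](c1cc(OCc2ccccc2)c(OCc2ccccc2)c(OCc2ccccc2)c1)C1([Li])SCCCS1 | intermediate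
10 | open-chain adduct: lithium alkoxide of 5 bearing at dithiane C2 the N-lithio ketimine of the 5-bromo-2-fluoro-4-(triisopropylsilyloxy)phenyl ketone | [Li]O[C@H](c1cc(OCc2ccccc2)c(OCc2ccccc2)c(OCc2ccccc2)c1)C1(SCCCS1)C(=N[Li])c1cc(Br)c(O[Si](C(C)C)(C(C)C)C(C)C)cc1F | intermediate
11 | (2R)-6-bromo-4-(lithioimino)-2-[3,4,5-tris(benzyloxy)phenyl]-7-[(triisopropylsilyl)oxy]spiro[chromane-3,2'-[1,3]dithiane] | [Li]N=C1c2cc(Br)c(O[Si](C(C)C)(C(C)C)C(C)C)cc2O[C@H](c2cc(OCc3ccccc3)c(OCc3ccccc3)c(OCc3ccccc3)c2)C12SCCCS2 | intermediate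
12 | (2R)-6-bromo-2-[3,4,5-tris(benzyloxy)phenyl]-7-[(triisopropylsilyl)oxy]spiro[chromane-3,2'-[1,3]dithian]-4-one | O=C1c2cc(Br)c(O[Si](C(C)C)(C(C)C)C(C)C)cc2O[C@H](c2cc(OCc3ccccc3)c(OCc3ccccc3)c(OCc3ccccc3)c2)C12SCCCS2 | intermediate
13 | (2R,4R)-6-bromo-2-[3,4,5-tris(benzyloxy)phenyl]-7-[(triisopropylsilyl)oxy]spiro[chromane-3,2'-[1,3]dithian]-4-ol (4-OH cis to the C2 aryl group) | CC(C)[Si](C(C)C)(C(C)C)Oc1c(Br)cc2c(c1)O[C@H](c3cc(OCc4ccccc4)c(OCc4ccccc4)c(OCc4ccccc4)c3)C1(SCCCS1)[C@@H]2O | intermediate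
14 | (2R,4R)-6-bromo-4-hydroxy-2-[3,4,5-tris(benzyloxy)phenyl]-7-[(triisopropylsilyl)oxy]chroman-3-one | CC(C)[Si](C(C)C)(C(C)C)Oc1c(Br)cc2c(c1)O[C@H](c3cc(OCc4ccccc4)c(OCc4ccccc4)c(OCc4ccccc4)c3)C(=O)[C@@H]2O | intermediate
15 | (2R,3R,4R)-6-bromo-2-[3,4,5-tris(benzyloxy)phenyl]-7-[(triisopropylsilyl)oxy]chromane-3,4-diol (2,3-cis-3,4-cis) | CC(C)[Si](C(C)C)(C(C)C)Oc1c(Br)cc2c(c1)O[C@H](c3cc(OCc4ccccc4)c(OCc4ccccc4)c(OCc4ccccc4)c3)[C@H](O)[C@@H]2O | intermediate
16 | cis-fused 3,4-cyclic carbonate of 15 (2α-aryl; O3 and O4 both α) | CC(C)[Si](C(C)C)(C(C)C)Oc1c(Br)cc2c(c1)O[C@H](c3cc(OCc4ccccc4)c(OCc4ccccc4)c(OCc4ccccc4)c3)[C@@H]3OC(=O)O[C@H]23 | intermediate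
17 | 7-hydroxy analogue of 16 (cis-fused 3,4-cyclic carbonate of the 6-bromo-3,4,7-triol) | Oc1c(Br)cc2c(c1)O[C@H](c3cc(OCc4ccccc4)c(OCc4ccccc4)c(OCc4ccccc4)c3)[C@@H]3OC(=O)O[C@H]23 | intermediate
18 | 6,8-dibromo analogue of 17 | Oc1c(Br)cc2c(c1Br)O[C@H](c3cc(OCc4ccccc4)c(OCc4ccccc4)c(OCc4ccccc4)c3)[C@@H]3OC(=O)O[C@H]23 | intermediate
19 | (2R,3S)-6-bromo-3-hydroxy-2-[3,4,5-tris(benzyloxy)phenyl]-7-[(triisopropylsilyl)oxy]chroman-4-one (2,3-cis) | CC(C)[Si](C(C)C)(C(C)C)Oc1c(Br)cc2c(c1)O[C@H](c3cc(OCc4ccccc4)c(OCc4ccccc4)c(OCc4ccccc4)c3)[C@H](O)C2=O | intermediate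
20 | (2R,3S)-6-bromo-3-[(tert-butyldimethylsilyl)oxy]-2-[3,4,5-tris(benzyloxy)phenyl]-7-[(triisopropylsilyl)oxy]chroman-4-one (2,3-cis) | CC(C)[Si](C(C)C)(C(C)C)Oc1c(Br)cc2c(c1)O[C@H](c3cc(OCc4ccccc4)c(OCc4ccccc4)c(OCc4ccccc4)c3)[C@H](O[Si](C)(C)C(C)(C)C)C2=O | intermediate
21 | (−)-epicatechin, (2R,3R)-2-(3,4-dihydroxyphenyl)chromane-3,5,7-triol | Oc1cc(O)c2c(c1)O[C@H](c1ccc(O)c(O)c1)[C@H](O)C2 | starting material
22 | (2R,3R)-3,5,7-tris(benzyloxy)-2-[3,4-bis(benzyloxy)phenyl]chromane | c1c(OCc3ccccc3)cc(OCc3ccccc3)c2c1O[C@H](c1ccc(OCc3ccccc3)c(OCc3ccccc3)c1)[C@H](OCc1ccccc1)C2 | intermediate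
23 | (2R,3R)-8-bromo-3,5,7-tris(benzyloxy)-2-[3,4-bis(benzyloxy)phenyl]chromane | Brc1c(OCc3ccccc3)cc(OCc3ccccc3)c2c1O[C@H](c1ccc(OCc3ccccc3)c(OCc3ccccc3)c1)[C@H](OCc1ccccc1)C2 | intermediate
24 | (2R,3R)-8-lithio-3,5,7-tris(benzyloxy)-2-[3,4-bis(benzyloxy)phenyl]chromane | [Li]c1c(OCc3ccccc3)cc(OCc3ccccc3)c2c1O[C@H](c1ccc(OCc3ccccc3)c(OCc3ccccc3)c1)[C@H](OCc1ccccc1)C2 | intermediate
25 | tertiary carbinol: 20 with the penta-O-benzylepicatechin-8-yl group added at C4 (2α-aryl; 3α-OTBS; 4β-aryl; 4α-OH) | CC(C)[Si](C(C)C)(C(C)C)Oc1c(Br)cc2c(c1)O[C@H](c3cc(OCc4ccccc4)c(OCc4ccccc4)c(OCc4ccccc4)c3)[C@H](O[Si](C)(C)C(C)(C)C)[C@@]2(O)c1c(OCc3ccccc3)cc(OCc3ccccc3)c2c1O[C@H](c1ccc(OCc3ccccc3)c(OCc3ccccc3)c1)[C@H](OCc1ccccc1)C2 | intermediate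
26 | 6-bromo-3-O-TBS-7-O-TIPS-3',4',5'-tri-O-benzyl-epirobinetinidol-(4α→8)-penta-O-benzylepicatechin (upper unit 2,3-cis-3,4-cis) | CC(C)[Si](C(C)C)(C(C)C)Oc1c(Br)cc2c(c1)O[C@H](c3cc(OCc4ccccc4)c(OCc4ccccc4)c(OCc4ccccc4)c3)[C@H](O[Si](C)(C)C(C)(C)C)[C@@H]2c1c(OCc3ccccc3)cc(OCc3ccccc3)c2c1O[C@H](c1ccc(OCc3ccccc3)c(OCc3ccccc3)c1)[C@H](OCc1ccccc1)C2 | intermediate
27 | 6-bromo-3',4',5'-tri-O-benzyl-epirobinetinidol-(4α→8)-penta-O-benzylepicatechin | Oc1c(Br)cc2c(c1)O[C@H](c3cc(OCc4ccccc4)c(OCc4ccccc4)c(OCc4ccccc4)c3)[C@H](O)[C@@H]2c1c(OCc3ccccc3)cc(OCc3ccccc3)c2c1O[C@H](c1ccc(OCc3ccccc3)c(OCc3ccccc3)c1)[C@H](OCc1ccccc1)C2 | intermediate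
28 | para-quinone methide from 18 (C7=O, C4a=C4; 6,8-dibromo; 2α-aryl; 3α-O-carboxylate as cesium salt) | O=C1C(Br)=C2O[C@H](c3cc(OCc4ccccc4)c(OCc4ccccc4)c(OCc4ccccc4)c3)[C@H](OC(=O)[O-])C=C2C=C1Br.[Cs+] | intermediate
29 | 6,8-dibromo-3',4',5'-tri-O-benzyl-epirobinetinidol-(4β→8)-6-bromo-3',4',5'-tri-O-benzyl-epirobinetinidol-(4α→8)-penta-O-benzylepicatechin | Oc1c(Br)cc2c(c1Br)O[C@H](c3cc(OCc4ccccc4)c(OCc4ccccc4)c(OCc4ccccc4)c3)[C@H](O)[C@H]2c1c(O)c(Br)cc2c1O[C@H](c3cc(OCc4ccccc4)c(OCc4ccccc4)c(OCc4ccccc4)c3)[C@H](O)[C@@H]2c1c(OCc3ccccc3)cc(OCc3ccccc3)c2c1O[C@H](c1ccc(OCc3ccccc3)c(OCc3ccccc3)c1)[C@H](OCc1ccccc1)C2 | intermediate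
30 | epirobinetinidol-(4β→8)-epirobinetinidol-(4α→8)-epicatechin; top unit (2R,3R,4R), middle unit (2R,3R,4S), bottom unit (2R,3R); epirobinetinidol = (2R,3R)-2-(3,4,5-trihydroxyphenyl)chromane-3,7-diol | Oc1ccc2c(c1)O[C@H](c1cc(O)c(O)c(O)c1)[C@H](O)[C@H]2c1c(O)ccc2c1O[C@H](c1cc(O)c(O)c(O)c1)[C@H](O)[C@@H]2c1c(O)cc(O)c2c1O[C@H](c1ccc(O)c(O)c1)[C@H](O)C2 | target

**Count**

Total steps: 20. Longest linear sequence: 13 steps (1, 2, 5, 6, 7, 8, 12, 13, 16, 17, 18, 19, 20).

**Steps most likely to fail**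

Step 5. The alkoxide may displace fluoride too slowly at the N-lithio ketimine stage, where C8a is only weakly activated, and the carbanion may attack the C–F carbon in competition. The fallback makes the two bonds in two known operations. It sets out from 5 and 8: the dianion of 5 is added to 8 as before, and the mixture is hydrolysed cold with aqueous HCl to the open-chain ketone (R)-[2-(hydroxy{3,4,5-tris(benzyloxy)phenyl}methyl)-1,3-dithian-2-yl][5-bromo-2-fluoro-4-(triisopropylsilyloxy)phenyl]methanone F1 (addition of a lithiated dithiane to a nitrile). The ortho-fluoroaryl ketone, now strongly activated, is then closed by intramolecular SNAr with K2CO3 in DMF at 0 °C, kept cold to outrun retro-aldol cleavage. This comes back to the route at 12.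

Step 19. The quinone methide may tautomerize to the flav-3-ene, and the phenolate may be O-alkylated or react too slowly at the hindered C8. The fallback is the classical cationic flavan-3,4-diol condensation. It sets out from 15 and 27: 15 is desilylated with n-Bu4NF to (2R,3R,4R)-6-bromo-2-[3,4,5-tris(benzyloxy)phenyl]chromane-3,4,7-triol F2, which is brominated at C8 with NBS to the 6,8-dibromo triol F3. F3 is then condensed with 27 under BF3·OEt2 in CH2Cl2/THF at −20 °C through the C4 benzylic cation, with attack anti to the C3 hydroxyl. This comes back to the route at 29.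

Step 7. The freshly unmasked 4-hydroxy-3-ketone may undergo acyloin isomerization to the 3-hydroxy-4-ketone, C4 epimerization or over-oxidation. The fallback avoids the free α-ketol. It sets out from 13, which is silylated with Et3SiOTf and 2,6-lutidine to the 4-O-triethylsilyl ether F4. F4 is unmasked with I2/NaHCO3 to the 4-(triethylsilyloxy)chroman-3-one F5, which cannot tautomerize, and F5 is reduced with LiBH(s-Bu)3 to the 2,3-cis 3-hydroxy-4-(triethylsilyloxy) compound F6. The triethylsilyl group is then removed with PPTS in MeOH, which comes back to the route at 15.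

**Further compounds**

F1 | step 5 | (R)-[2-(hydroxy{3,4,5-tris(benzyloxy)phenyl}methyl)-1,3-dithian-2-yl][5-bromo-2-fluoro-4-(triisopropylsilyloxy)phenyl]methanone | O[C@H](c1cc(OCc2ccccc2)c(OCc2ccccc2)c(OCc2ccccc2)c1)C1(SCCCS1)C(=O)c1cc(Br)c(O[Si](C(C)C)(C(C)C)C(C)C)cc1F
F2 | step 19 | (2R,3R,4R)-6-bromo-2-[3,4,5-tris(benzyloxy)phenyl]chromane-3,4,7-triol | Oc1c(Br)cc2c(c1)O[C@H](c3cc(OCc4ccccc4)c(OCc4ccccc4)c(OCc4ccccc4)c3)[C@H](O)[C@@H]2O
F3 | step 19 | (2R,3R,4R)-6,8-dibromo-2-[3,4,5-tris(benzyloxy)phenyl]chromane-3,4,7-triol | Oc1c(Br)cc2c(c1Br)O[C@H](c3cc(OCc4ccccc4)c(OCc4ccccc4)c(OCc4ccccc4)c3)[C@H](O)[C@@H]2O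
F4 | step 7 | 4-O-triethylsilyl ether of 13 | CC(C)[Si](C(C)C)(C(C)C)Oc1c(Br)cc2c(c1)O[C@H](c3cc(OCc4ccccc4)c(OCc4ccccc4)c(OCc4ccccc4)c3)C1(SCCCS1)[C@@H]2O[Si](CC)(CC)CC
F5 | step 7 | 4-O-triethylsilyl ether of 14 | CC(C)[Si](C(C)C)(C(C)C)Oc1c(Br)cc2c(c1)O[C@H](c3cc(OCc4ccccc4)c(OCc4ccccc4)c(OCc4ccccc4)c3)C(=O)[C@@H]2O[Si](CC)(CC)CC
F6 | step 7 | 4-O-triethylsilyl ether of 15 (free 3-OH cis to the C2 aryl group) | CC(C)[Si](C(C)C)(C(C)C)Oc1c(Br)cc2c(c1)O[C@H](c3cc(OCc4ccccc4)c(OCc4ccccc4)c(OCc4ccccc4)c3)[C@H](O)[C@@H]2O[Si](CC)(CC)CC
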